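**Plan**
- Retrosynthetic cuts, in order: (i) the enol ether bond O1–C6 of the pyranone (cyclodehydration of a 6-hydroxy-2,4-dione); (ii) O1–C2 and C3–C4 together, as the retron of a 2-isoxazoline made from a nitrile oxide and a terminal C=C; (iii) the side-chain bond C1'–C2'.
- Enabling feature: ring atoms O1–C2(H)–C3H2–C4(=O) are an aldol unit whose C3 is unsubstituted. A C≡N–O dipole that already carries C4, C5 and the masked acetyl carbon C6 can place its oxygen on C2 and its carbon on C3 of a CH2=CH unit. The nitrogen and the isoxazoline ring are temporary helpers.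
- Forward order: hydroximoyl chloride from ethyl acetoacetate ethylene ketal; zinc/tartrate-directed cycloaddition to allyl alcohol (isoxazoline ring); triflate and copper-catalysed coupling with the (Z)-icos-11-enyl Grignard reagent (chain joined); Mo(CO)6 opening of the isoxazoline; acid removes the ketal and closes the pyranone ring.
- Stereochemistry: the only stereocentre (C2, R) is set in the cycloaddition by (S,S)-diisopropyl tartrate on zinc, and no bond to it is made or broken afterwards. The Z-alkene comes in with (Z)-icos-11-en-1-ol.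

Key step: step 4

Assumption: the zinc/tartrate cycloaddition is taken to follow the sense of induction established for this reaction type ((R,R)-tartrate leading to the 5R hydroxymethyl isoxazoline), so the (S,S)-tartrate is specified for the 5S adduct; the antipodal tartrate would be used if the sense proves reversed for this dipole.

**Step 1**
Reactants: 1 ethyl 2-(2-methyl-1,3-dioxolan-2-yl)acetate
Product: 2 2-(2-methyl-1,3-dioxolan-2-yl)acetaldehyde
Conditions: DIBAL-H (1.05 equiv), CH2Cl2, −78 °C; Rochelle salt work-up; used without storage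
Reagents that add atoms: none
Why: DIBAL-H partial reduction of an ester, in which the tetrahedral aluminium hemiacetal persists at −78 °C and releases the aldehyde only on work-up, while the ketal is inert to hydride and to the buffered work-up.

**Step 2**
Reactants: 2 2-(2-methyl-1,3-dioxolan-2-yl)acetaldehyde
Product: 3 2-(2-methyl-1,3-dioxolan-2-yl)acetaldehyde oxime (E/Z mixture)
Conditions: NH2OH·HCl, NaHCO3, EtOH/H2O, 0 °C → rt
Reagents that add atoms: hydroxylamine hydrochloride, Cl.NO
Why: Oxime formation by condensation of the aldehyde with hydroxylamine under bicarbonate buffering, which is mild enough for the dioxolane; the E/Z mixture is of no consequence because both isomers are chlorinated at the same carbon.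

**Step 3**
Reactants: 3 2-(2-methyl-1,3-dioxolan-2-yl)acetaldehyde oxime
Product: 4 N-hydroxy-2-(2-methyl-1,3-dioxolan-2-yl)ethanimidoyl chloride (hydroximoyl chloride)
Conditions: NCS, pyridine (cat.), CHCl3, 0 °C → rt; aqueous wash, dried CHCl3 solution used directly
Reagents that add atoms: N-chlorosuccinimide, O=C1CCC(=O)N1Cl
Why: Electrophilic chlorination of the aldoxime carbon with NCS (hydroximoyl chloride synthesis), the standard entry to nitrile oxide precursors, with pyridine buffering adventitious HCl so that the ketal is kept.

**Step 4**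
Reactants: 4 N-hydroxy-2-(2-methyl-1,3-dioxolan-2-yl)ethanimidoyl chloride; 5 allyl alcohol (prop-2-en-1-ol)
Product: 7 [(5S)-3-[(2-methyl-1,3-dioxolan-2-yl)methyl]-4,5-dihydro-1,2-oxazol-5-yl]methanol, via nitrile oxide 6 (not isolated)
Conditions: 5, Et2Zn (1 equiv), CHCl3, 0 °C; (S,S)-diisopropyl tartrate (1 equiv); Et2Zn (1 equiv); then 4 by slow addition, 0 °C
Reagents that add atoms: none
Why: The ethylzinc alkoxide of 5 and the zinc salt of (S,S)-diisopropyl tartrate assemble into a tartrate-bridged dizinc complex whose basic site dehydrochlorinates 4 to nitrile oxide 6, held on zinc through its oxygen, and a concerted but asynchronous 1,3-dipolar cycloaddition then joins the dipole carbon to the terminal CH2 and the dipole oxygen to the internal CH of the zinc-bound allyloxide. The closest known reaction type is the zinc/tartrate-mediated asymmetric nitrile oxide cycloaddition to allylic alcohols, the enantioselective form of the metal-alkoxide-directed nitrile oxide cycloaddition. The 2-isoxazoline ring is closed by a suprafacial [3+2] cycloaddition, both ring bonds forming in the same event, and this five-membered ring is only a temporary carrier of the aldol unit. The new stereocentre (C5 of the isoxazoline, later C2 of the pyranone) is controlled by the C2-symmetric tartrate, which leaves one enantioface of the coordinated alkene open to the zinc-bound dipole; the S descriptor of 7 corresponds in space to the R centre of the target. The step needs regioselectivity (oxygen to the substituted carbon), which monosubstituted alkenes show inherently toward nitrile oxides and which the alkoxide–zinc–dipole tether reinforces, and facial selectivity, which rests on the tartrate. Dimerisation of 6 to a furoxan, the main competing path, is held back by slow addition of 4 so that free dipole does not accumulate.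

**Step 5**
Reactants: 7 [(5S)-3-[(2-methyl-1,3-dioxolan-2-yl)methyl]-4,5-dihydro-1,2-oxazol-5-yl]methanol
Product: 8 [(5S)-3-[(2-methyl-1,3-dioxolan-2-yl)methyl]-4,5-dihydro-1,2-oxazol-5-yl]methyl trifluoromethanesulfonate
Conditions: Tf2O, 2,6-lutidine, CH2Cl2, −78 → −40 °C; crude triflate used at once
Reagents that add atoms: trifluoromethanesulfonic anhydride, O=S(=O)(OS(=O)(=O)C(F)(F)F)C(F)(F)F
Why: O-Sulfonylation of a primary alcohol with triflic anhydride and a hindered base at low temperature, under which the weakly basic isoxazoline nitrogen and the ketal are inert.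

**Step 6**
Reactants: 9 (Z)-icos-11-en-1-ol
Product: 10 (Z)-1-bromoicos-11-ene
Conditions: CBr4, PPh3, CH2Cl2, 0 °C
Reagents that add atoms: tetrabromomethane, BrC(Br)(Br)Br
Why: Appel reaction, an SN2 displacement of the oxyphosphonium group by bromide at a primary carbon, which leaves the remote Z-alkene untouched.

**Step 7**
Reactants: 8 [(5S)-3-[(2-methyl-1,3-dioxolan-2-yl)methyl]-4,5-dihydro-1,2-oxazol-5-yl]methyl trifluoromethanesulfonate; 10 (Z)-1-bromoicos-11-ene
Product: 12 (5R)-5-[(12Z)-henicos-12-en-1-yl]-3-[(2-methyl-1,3-dioxolan-2-yl)methyl]-4,5-dihydro-1,2-oxazole, via Grignard reagent 11 (not isolated)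
Conditions: 10, Mg, THF, rt; then 8, CuBr·SMe2 (10 mol %), Et2O/THF, −40 → 0 °C
Reagents that add atoms: none
Why: Copper-catalysed cross-coupling of a Grignard reagent with a primary alkyl triflate (SN2 displacement by a transient alkylcuprate), a reaction type that works well on primary triflates bearing a β-oxygen and that should outrun addition to the C=N bond at low temperature; the stereocentre is one carbon away from the reacting centre, and its descriptor changes from S to R only through the priority rules.

**Step 8**
Reactants: 12 (5R)-5-[(12Z)-henicos-12-en-1-yl]-3-[(2-methyl-1,3-dioxolan-2-yl)methyl]-4,5-dihydro-1,2-oxazole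
Product: 14 (4R,16Z)-4-hydroxy-1-(2-methyl-1,3-dioxolan-2-yl)pentacos-16-en-2-one, via β-hydroxy imine 13 (not isolated)
Conditions: Mo(CO)6 (1 equiv), MeCN/H2O (15:1), 80 °C
Reagents that add atoms: water, O
Why: Reductive cleavage of the isoxazoline N–O bond by Mo(CO)6 in wet acetonitrile followed by hydrolysis of the β-hydroxy imine (unmasking of the aldol), chosen over hydrogenolysis because it spares the Z-alkene; the carbinol centre is not involved.

**Step 9**
Reactants: 14 (4R,16Z)-4-hydroxy-1-(2-methyl-1,3-dioxolan-2-yl)pentacos-16-en-2-one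
Product: 17 (2R)-2-[(12Z)-henicos-12-en-1-yl]-6-methyl-2,3-dihydro-4H-pyran-4-one (target), via hydroxy diketone 15 (not isolated), via cyclic hemiketal 16 (not isolated)
Conditions: 2 M aq. HCl, THF, rt; then TsOH·H2O (cat.), CH2Cl2, rt
Reagents that add atoms: none
Why: Acid hydrolysis of the dioxolane, then 6-exo-trig hemiketalisation of the δ-hydroxyl onto the liberated methyl ketone and dehydration to the vinylogous ester (the cyclodehydration route to 2-alkyl-6-methyl-2,3-dihydro-4H-pyran-4-ones); the C–O bond at the stereocentre is never broken, so the R configuration should be retained.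

**Compound list**
1 | ethyl 2-(2-methyl-1,3-dioxolan-2-yl)acetate | CCOC(=O)CC1(C)OCCO1 | starting material
2 | 2-(2-methyl-1,3-dioxolan-2-yl)acetaldehyde | O=CCC1(C)OCCO1 | intermediate
3 | 2-(2-methyl-1,3-dioxolan-2-yl)acetaldehyde oxime (E/Z mixture) | ON=CCC1(C)OCCO1 | intermediate
4 | N-hydroxy-2-(2-methyl-1,3-dioxolan-2-yl)ethanimidoyl chloride | ON=C(Cl)CC1(C)OCCO1 | intermediate
5 | allyl alcohol (prop-2-en-1-ol) | C=CCO | starting material
6 | 2-(2-methyl-1,3-dioxolan-2-yl)acetonitrile oxide (zinc-bound, not isolated) | CC1(CC#[N+][O-])OCCO1 | intermediate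
7 | [(5S)-3-[(2-methyl-1,3-dioxolan-2-yl)methyl]-4,5-dihydro-1,2-oxazol-5-yl]methanol | OC[C@@H]1CC(CC2(C)OCCO2)=NO1 | intermediate
8 | [(5S)-3-[(2-methyl-1,3-dioxolan-2-yl)methyl]-4,5-dihydro-1,2-oxazol-5-yl]methyl trifluoromethanesulfonate | O=S(=O)(OC[C@@H]1CC(CC2(C)OCCO2)=NO1)C(F)(F)F | intermediate
9 | (Z)-icos-11-en-1-ol | CCCCCCCC/C=C\CCCCCCCCCCO | starting material
10 | (Z)-1-bromoicos-11-ene | CCCCCCCC/C=C\CCCCCCCCCCBr | intermediate
11 | (Z)-icos-11-en-1-ylmagnesium bromide (not isolated) | CCCCCCCC/C=C\CCCCCCCCCC[Mg]Br | intermediate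
12 | (5R)-5-[(12Z)-henicos-12-en-1-yl]-3-[(2-methyl-1,3-dioxolan-2-yl)methyl]-4,5-dihydro-1,2-oxazole | CCCCCCCC/C=C\CCCCCCCCCCC[C@@H]1CC(CC2(C)OCCO2)=NO1 | intermediate
13 | (4R,16Z)-2-imino-1-(2-methyl-1,3-dioxolan-2-yl)pentacos-16-en-4-ol (not isolated) | CCCCCCCC/C=C\CCCCCCCCCCC[C@@H](O)CC(=N)CC1(C)OCCO1 | intermediate
14 | (4R,16Z)-4-hydroxy-1-(2-methyl-1,3-dioxolan-2-yl)pentacos-16-en-2-one | CCCCCCCC/C=C\CCCCCCCCCCC[C@@H](O)CC(=O)CC1(C)OCCO1 | intermediate
15 | (6R,18Z)-6-hydroxyheptacos-18-ene-2,4-dione (not isolated) | CCCCCCCC/C=C\CCCCCCCCCCC[C@@H](O)CC(=O)CC(C)=O | intermediate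
16 | (6R)-6-[(12Z)-henicos-12-en-1-yl]-2-hydroxy-2-methyloxan-4-one (anomer mixture, not isolated) | CCCCCCCC/C=C\CCCCCCCCCCC[C@@H]1CC(=O)CC(C)(O)O1 | intermediate
17 | (2R)-2-[(12Z)-henicos-12-en-1-yl]-6-methyl-2,3-dihydro-4H-pyran-4-one | CCCCCCCC/C=C\CCCCCCCCCCC[C@@H]1CC(=O)C=C(C)O1 | target

**Step count and risks**
Total steps: 9. Longest linear sequence: 8 steps (steps 1–5 and 7–9); step 6 is the side branch.

Steps most likely to fail:

1. Step 4. The risk is poor facial selectivity, because the ketal oxygens of the dipole may bind zinc and loosen the tartrate-controlled arrangement, together with dimerisation of the nitrile oxide. Fallback (resolution in place of asymmetric induction): setting out from 4 and 5, cycloaddition without the chiral zinc complex (Et3N, Et2O, slow addition) would give racemic [3-[(2-methyl-1,3-dioxolan-2-yl)methyl]-4,5-dihydro-1,2-oxazol-5-yl]methanol F1. This is resolved by preparative chromatography on a chiral stationary phase (amylose tris(3,5-dimethylphenylcarbamate), supercritical CO2/MeOH). The 5S enantiomer is 7, where the route is rejoined.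

2. Step 7. The risk is deprotonation next to the C=N bond by the basic Grignard reagent with fragmentation of the isoxazoline, addition to C=N, or decomposition of the triflate before coupling. Fallback (non-basic organozinc and palladium catalysis in place of the cuprate displacement): setting out from 7 and 10, alcohol 7 is converted (I2, PPh3, imidazole, CH2Cl2) into (5S)-5-(iodomethyl)-3-[(2-methyl-1,3-dioxolan-2-yl)methyl]-4,5-dihydro-1,2-oxazole F2. Bromide 10 is converted (Zn dust, LiCl, THF) into (Z)-icos-11-en-1-ylzinc bromide F3. An alkyl–alkyl Negishi coupling with PdCl2(IPr)(3-chloropyridine) (IPr = 1,3-bis(2,6-diisopropylphenyl)imidazol-2-ylidene) in THF/NMP at rt should join them to 12, where the route is rejoined.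

3. Step 9. The risk is loss of water from the aldol unit before ring closure, followed by reclosure through oxa-Michael addition without stereocontrol, which would erode enantiomeric purity. Fallback (ketal removal separated from ring closure by temporary protection of the carbinol): setting out from 14, silylation (TBSOTf, 2,6-lutidine, CH2Cl2, −78 °C) gives (4R,16Z)-4-[(tert-butyldimethylsilyl)oxy]-1-(2-methyl-1,3-dioxolan-2-yl)pentacos-16-en-2-one F4. Mild ketal hydrolysis (AcOH/THF/H2O, 40 °C) gives (6R,18Z)-6-[(tert-butyldimethylsilyl)oxy]heptacos-18-ene-2,4-dione F5. HF·pyridine in THF at 0 °C then frees the hydroxyl at low temperature and rejoins the route at 15, which should close to 17 in the same flask.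

**Further compounds**
F1 | step 4 | racemic [3-[(2-methyl-1,3-dioxolan-2-yl)methyl]-4,5-dihydro-1,2-oxazol-5-yl]methanol | OCC1CC(CC2(C)OCCO2)=NO1
F2 | step 7 | (5S)-5-(iodomethyl)-3-[(2-methyl-1,3-dioxolan-2-yl)methyl]-4,5-dihydro-1,2-oxazole | IC[C@@H]1CC(CC2(C)OCCO2)=NO1
F3 | step 7 | (Z)-icos-11-en-1-ylzinc bromide | CCCCCCCC/C=C\CCCCCCCCCC[Zn]Br
F4 | step 9 | (4R,16Z)-4-[(tert-butyldimethylsilyl)oxy]-1-(2-methyl-1,3-dioxolan-2-yl)pentacos-16-en-2-one | CCCCCCCC/C=C\CCCCCCCCCCC[C@@H](O[Si](C)(C)C(C)(C)C)CC(=O)CC1(C)OCCO1
F5 | step 9 | (6R,18Z)-6-[(tert-butyldimethylsilyl)oxy]heptacos-18-ene-2,4-dione | CCCCCCCC/C=C\CCCCCCCCCCC[C@@H](O[Si](C)(C)C(C)(C)C)CC(=O)CC(C)=O
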